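**Retrosynthetic overview**

- The target is 6,8-diprenylquercetin. The strategy rests on the C3(OH)–C4(=O) unit of pyranone ring C (O1, C2, C3, C4, C4a, C8a): in the 2,3-dihydro series it is an acyloin, the retron of a benzoin union of two formyl carbons.
- End game: global MOM removal ⇐ tetra-MOM flavonol ⇐ copper(II) dehydrogenation of a 3-hydroxyflavanone, which flattens C2 and C3.
- Key disconnection C3–C4: carbene-catalysed intramolecular crossed benzoin of an aryloxy dialdehyde that already holds O1–C2. Ring C is the only ring formed; rings A and B are bought.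
- Dialdehyde ⇐ diol ⇐ ester aldehyde, joined at O1–C2 by Mitsunobu etherification of a bis-MOM diprenyl phloroglucinaldehyde with methyl bis-MOM-mandelate. Ring A is mirror-symmetric (C5/C7 oxygens, C6/C8 prenyls), so either ortho oxygen can become O1.
- Ring A piece from C-diprenylation of 2,4,6-trihydroxybenzaldehyde; the ring B/C2/C3 piece from 3,4-dihydroxymandelic acid.

Key step: step 8

Remark: the target has no stereocentre (planar flavonol, achiral prenyl chains), so there is no enantiomer to select. All chiral intermediates are racemic, and their centres (C2, C3) are erased in step 9.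

**Route**

Step 1
Reactants: 1 2,4,6-trihydroxybenzaldehyde; 2 prenyl bromide (1-bromo-3-methylbut-2-ene)
Product: 3 2,4,6-trihydroxy-3,5-bis(3-methylbut-2-enyl)benzaldehyde
Conditions: 2 (2.1 equiv), KOH (3 equiv), H2O, 0 °C to rt
Reagents that add atoms: none
Why: C-alkylation of the ambident phloroglucinolate, whose hydrogen-bonded oxygens in water leave the two equivalent free ring carbons C3 and C5 to take up the allylic bromide (the method used for diprenyl acylphloroglucinols); mono-, O- and gem-dialkylated by-products are expected and are removed by chromatography.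

Step 2
Reactants: 3 2,4,6-trihydroxy-3,5-bis(3-methylbut-2-enyl)benzaldehyde; 4 chloromethyl methyl ether
Product: 5 2-hydroxy-4,6-bis(methoxymethoxy)-3,5-bis(3-methylbut-2-enyl)benzaldehyde
Conditions: 4 (2.2 equiv), i-Pr2NEt, CH2Cl2, 0 °C to rt
Reagents that add atoms: none
Why: Williamson-type MOM etherification that should stop at two ethers, because the para hydroxyl and one ortho hydroxyl react while the last ortho hydroxyl is held in the hydrogen bond to the formyl oxygen; the two ortho hydroxyls are equivalent, so only one bis-ether can form.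

Step 3
Reactants: 6 rac-3,4-dihydroxymandelic acid
Product: 7 methyl rac-2-(3,4-dihydroxyphenyl)-2-hydroxyacetate
Conditions: MeOH, H2SO4 (cat.), rt, N2
Reagents that add atoms: methanol (CO)
Why: Fischer esterification of an α-hydroxy acid, kept at room temperature so that the benzylic hydroxyl, whose ionisation the adjacent ester disfavours, is not exchanged for methoxyl.

Step 4
Reactants: 7 methyl rac-2-(3,4-dihydroxyphenyl)-2-hydroxyacetate; 4 chloromethyl methyl ether
Product: 8 methyl rac-2-[3,4-bis(methoxymethoxy)phenyl]-2-hydroxyacetate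
Conditions: 4 (2.2 equiv), K2CO3, acetone, 0 °C to rt, N2
Reagents that add atoms: none
Why: Williamson etherification in which carbonate ionises only the two phenols, so the un-ionised secondary alcohol should stay free for step 5.

Step 5
Reactants: 5 2-hydroxy-4,6-bis(methoxymethoxy)-3,5-bis(3-methylbut-2-enyl)benzaldehyde; 8 methyl rac-2-[3,4-bis(methoxymethoxy)phenyl]-2-hydroxyacetate
Product: 9 methyl rac-2-[3,4-bis(methoxymethoxy)phenyl]-2-[2-formyl-3,5-bis(methoxymethoxy)-4,6-bis(3-methylbut-2-enyl)phenoxy]acetate
Conditions: PPh3, DIAD, THF, 0 °C to rt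
Reagents that add atoms: none
Why: Mitsunobu etherification forming O1–C2, in which the acidic ortho-formyl phenol is a competent pronucleophile and the mandelate alkoxyphosphonium is an activated SN2 centre with no β-hydrogen to eliminate; the centre is racemic, so inversion is of no consequence.

Step 6
Reactants: 9 methyl rac-2-[3,4-bis(methoxymethoxy)phenyl]-2-[2-formyl-3,5-bis(methoxymethoxy)-4,6-bis(3-methylbut-2-enyl)phenoxy]acetate
Product: 10 rac-2-[3,4-bis(methoxymethoxy)phenyl]-2-[2-(hydroxymethyl)-3,5-bis(methoxymethoxy)-4,6-bis(3-methylbut-2-enyl)phenoxy]ethanol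
Conditions: LiAlH4, THF, 0 °C; aq. NaOH work-up
Reagents that add atoms: none
Why: Hydride reduction of the ester and the aryl aldehyde to a storable diol, with MOM acetals, aryl ethers and prenyl alkenes inert to LiAlH4; the electron-rich benzylic alcohol is kept away from acid.

Step 7
Reactants: 10 rac-2-[3,4-bis(methoxymethoxy)phenyl]-2-[2-(hydroxymethyl)-3,5-bis(methoxymethoxy)-4,6-bis(3-methylbut-2-enyl)phenoxy]ethanol
Product: 11 rac-2-[3,4-bis(methoxymethoxy)phenyl]-2-[2-formyl-3,5-bis(methoxymethoxy)-4,6-bis(3-methylbut-2-enyl)phenoxy]acetaldehyde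
Conditions: IBX (3 equiv), DMSO, rt; crude product used at once
Reagents that add atoms: none
Why: Hypervalent-iodine (IBX) oxidation takes both the primary and the benzylic alcohol to the aldehyde stage and no further under base-free conditions, so the enolisable C2–H centre of the dialdehyde is not exposed to base before the key step.

Step 8
Reactants: 11 rac-2-[3,4-bis(methoxymethoxy)phenyl]-2-[2-formyl-3,5-bis(methoxymethoxy)-4,6-bis(3-methylbut-2-enyl)phenoxy]acetaldehyde
Product: 13 rac-(2R*,3R*)-3-hydroxy-5,7-bis(methoxymethoxy)-2-[3,4-bis(methoxymethoxy)phenyl]-6,8-bis(3-methylbut-2-enyl)chroman-4-one (2,3-trans), via 4-hydroxychroman-3-one regioisomer 12 (not isolated)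
Conditions: 2-(pentafluorophenyl)-6,7-dihydro-5H-pyrrolo[2,1-c][1,2,4]triazol-2-ium tetrafluoroborate (20 mol%), i-Pr2NEt (20 mol%), CH2Cl2 (0.02 M), 0 °C to rt, Ar
Reagents that add atoms: none
Why: The triazolylidene adds reversibly to a formyl group, most readily the unhindered aliphatic one at C3; proton transfer gives the enaminol (Breslow intermediate), whose nucleophilic carbon attacks the aryl formyl carbon C4, and loss of the carbene leaves acyloin 12, which is expected to isomerise through the shared enediol (and by reversible retro-benzoin) to the aryl-conjugated 4-ketone 13, the compound also formed directly if the aryl aldehyde acts as donor. The closest known reaction type is the NHC-catalysed intramolecular crossed benzoin cyclisation of dialdehydes to cyclic acyloins and of 2-(2-oxoalkoxy)benzaldehydes to 3-hydroxychroman-4-ones. Ring C (O1, C2, C3, C4, C4a, C8a) closes 6-exo-trig by formation of C3–C4. The new centre C3 is alpha to the ketone and epimerisable, so the 2,3-trans (diequatorial) racemate is expected under thermodynamic control; this is immaterial because C2 and C3 are both flattened in step 9. Ring closure must outrun two leaks, expulsion of the O1 aryloxide from the C3 enaminol (the internal-redox path of α-aryloxy aldehydes) and 5-exo aldol of the C2 enol onto the aryl aldehyde; the six-membered intramolecular delivery, the only moderate nucleofugality of an electron-rich, doubly flanked phenoxide (well below the nitrophenoxide or carboxylate leaving groups that the redox path normally needs) and a catalytic amount of weak amine base at low temperature are relied on for this, while high dilution and the two ortho substituents suppress intermolecular benzoin. Regio- and diastereoisomeric acyloins need not be separated, since all are dehydrogenated to the same flavonol.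

Step 9
Reactants: 13 rac-(2R*,3R*)-3-hydroxy-5,7-bis(methoxymethoxy)-2-[3,4-bis(methoxymethoxy)phenyl]-6,8-bis(3-methylbut-2-enyl)chroman-4-one (with any 12 carried through)
Product: 15 3-hydroxy-5,7-bis(methoxymethoxy)-2-[3,4-bis(methoxymethoxy)phenyl]-6,8-bis(3-methylbut-2-enyl)-4H-chromen-4-one, via chromane-3,4-dione keto tautomer 14 (not isolated)
Conditions: Cu(OAc)2 (2.2 equiv), pyridine, 60 °C, N2; aq. EDTA work-up
Reagents that add atoms: none
Why: Copper(II) oxidation of the α-ketol to the 1,2-dione (benzoin-to-benzil type) through the copper enediolate gives 14, which enolises towards C2 to the aromatic pyranone of flavonol 15; oxygen is excluded because copper flavonolates are cleaved by O2, and MOM ethers and prenyl groups are inert to Cu(II) in pyridine.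

Step 10
Reactants: 15 3-hydroxy-5,7-bis(methoxymethoxy)-2-[3,4-bis(methoxymethoxy)phenyl]-6,8-bis(3-methylbut-2-enyl)-4H-chromen-4-one
Product: 16 3,5,7-trihydroxy-2-(3,4-dihydroxyphenyl)-6,8-bis(3-methylbut-2-enyl)-4H-chromen-4-one (6,8-diprenylquercetin, CNP0196011.0)
Conditions: 3 M aq. HCl–MeOH (1:5), 40 °C, stopped at full conversion
Reagents that add atoms: none
Why: Acid-catalysed acetal solvolysis removes the four MOM ethers via oxocarbenium ions trapped by methanol, under the mild conditions customary for MOM-protected prenylated flavonoids, with time and temperature limited so that protonation of the prenyl alkenes does not compete.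

**Compound list**

1 | 2,4,6-trihydroxybenzaldehyde | O=Cc1c(O)cc(O)cc1O | starting material
2 | prenyl bromide (1-bromo-3-methylbut-2-ene) | CC(C)=CCBr | starting material
3 | 2,4,6-trihydroxy-3,5-bis(3-methylbut-2-enyl)benzaldehyde | O=Cc1c(O)c(CC=C(C)C)c(O)c(CC=C(C)C)c1O | intermediate
4 | chloromethyl methyl ether | COCCl | starting material
5 | 2-hydroxy-4,6-bis(methoxymethoxy)-3,5-bis(3-methylbut-2-enyl)benzaldehyde | O=Cc1c(O)c(CC=C(C)C)c(OCOC)c(CC=C(C)C)c1OCOC | intermediate
6 | rac-3,4-dihydroxymandelic acid | OC(C(=O)O)c1ccc(O)c(O)c1 | starting material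
7 | methyl rac-2-(3,4-dihydroxyphenyl)-2-hydroxyacetate | COC(=O)C(O)c1ccc(O)c(O)c1 | intermediate
8 | methyl rac-2-[3,4-bis(methoxymethoxy)phenyl]-2-hydroxyacetate | COC(=O)C(O)c1ccc(OCOC)c(OCOC)c1 | intermediate
9 | methyl rac-2-[3,4-bis(methoxymethoxy)phenyl]-2-[2-formyl-3,5-bis(methoxymethoxy)-4,6-bis(3-methylbut-2-enyl)phenoxy]acetate | COC(=O)C(Oc1c(CC=C(C)C)c(OCOC)c(CC=C(C)C)c(OCOC)c1C=O)c1ccc(OCOC)c(OCOC)c1 | intermediate
10 | rac-2-[3,4-bis(methoxymethoxy)phenyl]-2-[2-(hydroxymethyl)-3,5-bis(methoxymethoxy)-4,6-bis(3-methylbut-2-enyl)phenoxy]ethanol | OCC(Oc1c(CC=C(C)C)c(OCOC)c(CC=C(C)C)c(OCOC)c1CO)c1ccc(OCOC)c(OCOC)c1 | intermediate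
11 | rac-2-[3,4-bis(methoxymethoxy)phenyl]-2-[2-formyl-3,5-bis(methoxymethoxy)-4,6-bis(3-methylbut-2-enyl)phenoxy]acetaldehyde | O=CC(Oc1c(CC=C(C)C)c(OCOC)c(CC=C(C)C)c(OCOC)c1C=O)c1ccc(OCOC)c(OCOC)c1 | intermediate
12 | rac-4-hydroxy-5,7-bis(methoxymethoxy)-2-[3,4-bis(methoxymethoxy)phenyl]-6,8-bis(3-methylbut-2-enyl)chroman-3-one (diastereomer mixture) | COCOc1ccc(cc1OCOC)C1Oc2c(CC=C(C)C)c(OCOC)c(CC=C(C)C)c(OCOC)c2C(O)C1=O | intermediate (not isolated)
13 | rac-(2R*,3R*)-3-hydroxy-5,7-bis(methoxymethoxy)-2-[3,4-bis(methoxymethoxy)phenyl]-6,8-bis(3-methylbut-2-enyl)chroman-4-one (2,3-trans; one enantiomer drawn) | COCOc1ccc(cc1OCOC)[C@H]1Oc2c(CC=C(C)C)c(OCOC)c(CC=C(C)C)c(OCOC)c2C(=O)[C@@H]1O | intermediate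
14 | rac-5,7-bis(methoxymethoxy)-2-[3,4-bis(methoxymethoxy)phenyl]-6,8-bis(3-methylbut-2-enyl)chromane-3,4-dione | COCOc1ccc(cc1OCOC)C1Oc2c(CC=C(C)C)c(OCOC)c(CC=C(C)C)c(OCOC)c2C(=O)C1=O | intermediate (not isolated)
15 | 3-hydroxy-5,7-bis(methoxymethoxy)-2-[3,4-bis(methoxymethoxy)phenyl]-6,8-bis(3-methylbut-2-enyl)-4H-chromen-4-one | COCOc1ccc(cc1OCOC)-c1oc2c(CC=C(C)C)c(OCOC)c(CC=C(C)C)c(OCOC)c2c(=O)c1O | intermediate
16 | 3,5,7-trihydroxy-2-(3,4-dihydroxyphenyl)-6,8-bis(3-methylbut-2-enyl)-4H-chromen-4-one (6,8-diprenylquercetin) | CC(C)=CCc1c(O)c(CC=C(C)C)c2oc(-c3ccc(O)c(O)c3)c(O)c(=O)c2c1O | target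

**Step count and risks**

Total steps: 10. Longest linear sequence: 8 steps (steps 1, 2, 5, 6, 7, 8, 9, 10 from 2,4,6-trihydroxybenzaldehyde; the mandelate branch through steps 3 and 4 is equally long).

Steps most likely to fail:

1. Step 8 (key step). The enaminol formed at the aliphatic aldehyde may fragment by loss of the O1 aryloxide before it closes the ring. The enolisable C2–H aldehyde may also undergo 5-exo aldol onto the aryl formyl group, or the carbene may simply fail to bring about closure onto the doubly flanked aldehyde. The fallback replaces carbene umpolung by reductive ketyl coupling. It sets out from dialdehyde 11: SmI2 (2.5 equiv) with t-BuOH in THF at −78 °C should reduce the aryl aldehyde to its ketyl, which adds to the aliphatic formyl group in an intramolecular pinacol coupling and gives rac-5,7-bis(methoxymethoxy)-2-[3,4-bis(methoxymethoxy)phenyl]-6,8-bis(3-methylbut-2-enyl)chromane-3,4-diol F1 as a diastereomer mixture. Oxidation of both carbinols of F1 with IBX in DMSO should give dione 14, which tautomerises to flavonol 15. The fallback comes back to the route at 15 and makes step 9 unnecessary.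

2. Step 5. Capture of the alkoxyphosphonium ion by the flanked, hydrogen-bonded phenol may be slow, so that the mandelate is consumed by alkylation of the reduced azodicarboxylate. The fallback turns the redox condensation into a plain SN2 displacement. It sets out from alcohol 8: MsCl and Et3N in CH2Cl2 at 0 °C should give methyl rac-2-[3,4-bis(methoxymethoxy)phenyl]-2-(methylsulfonyloxy)acetate F2, used crude. F2 is then displaced by the phenoxide of 5 (Cs2CO3, DMF, rt), and the fallback comes back to the route at 9.

3. Step 10. Under protic acid the prenyl alkenes may be protonated and captured by the freed neighbouring phenols (5-OH, 7-OH), closing 2,2-dimethylchroman rings, or may be hydrated. The fallback avoids protic acid by trans-protection to silyl ethers. It sets out from 15: TMSOTf with 2,2'-bipyridyl in CH3CN at 0 °C should convert the aryl MOM ethers (and the 3-OH) into trimethylsilyl ethers under buffered conditions, giving 3,5,7-tris(trimethylsilyloxy)-2-[3,4-bis(trimethylsilyloxy)phenyl]-6,8-bis(3-methylbut-2-enyl)-4H-chromen-4-one F3. Hydrolysis of F3 with water–MeOH at rt should then release the phenols, and the fallback comes back to the route at 16.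

**Further compounds**

F1 | step 8 | rac-5,7-bis(methoxymethoxy)-2-[3,4-bis(methoxymethoxy)phenyl]-6,8-bis(3-methylbut-2-enyl)chromane-3,4-diol (diastereomer mixture) | COCOc1ccc(cc1OCOC)C1Oc2c(CC=C(C)C)c(OCOC)c(CC=C(C)C)c(OCOC)c2C(O)C1O
F2 | step 5 | methyl rac-2-[3,4-bis(methoxymethoxy)phenyl]-2-(methylsulfonyloxy)acetate | COC(=O)C(OS(C)(=O)=O)c1ccc(OCOC)c(OCOC)c1
F3 | step 10 | 3,5,7-tris(trimethylsilyloxy)-2-[3,4-bis(trimethylsilyloxy)phenyl]-6,8-bis(3-methylbut-2-enyl)-4H-chromen-4-one | CC(C)=CCc1c(O[Si](C)(C)C)c(CC=C(C)C)c2oc(-c3ccc(O[Si](C)(C)C)c(O[Si](C)(C)C)c3)c(O[Si](C)(C)C)c(=O)c2c1O[Si](C)(C)C
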